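## Structural features

The target is a labdane in which a trans-decalin (ring A: C1–C5 and C10; ring B: C5–C10) carries a gem-dimethyl group at C4, an angular methyl group at C10, an equatorial 8α-methyl group and an axial 6β-acetoxy group. C9 is a spiro centre that ring B shares with a tetrahydrofuran (ring C: O, C9, C11, C12, C13), and C13 is a second spiro centre that ring C shares with a γ-lactone (ring D: C13, C14, C15, O, C16). Five of the six stereocentres are contiguous around ring B (C5, C6, C8, C9, C10); C9 and C10 are adjacent and both fully substituted, C10 is separated from the quaternary C4 only by C5, and the sixth stereocentre, C13, is a fully substituted ether carbon with no stereocentre nearer than C9. The fragile groups are the hindered secondary acetate, the two tertiary C–O bonds of the ring-C ether (acid-labile), and ring D, a β-alkoxy lactone that base can open by expelling the C13–O bond. The real difficulty is the crowded run C4–C5–C10–C9, in particular the C4–C5 bond between a quaternary carbon and a carbon flanked by a second one, together with control of the remote C13. The key step exploits two facts: C5 is the α-carbon of the C6 oxygen function, so a C5=C6 enol silane in ring B makes C5 nucleophilic, and C4 is a tertiary gem-dimethyl carbon, so it is easily made cationic from a homoprenyl chain on C10; their union forms C4–C5 and closes ring A last. Ring B, ring C and the C9 stereocentre can then all come from one dearomatised para-substituted phenol.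

## Logic of the disconnections

19 ⇒ 18 ⇒ 17: the O–acyl bond at C6, then the O–Si bond. The acetate is placed last because an ester would not survive the carbonyl methylenation used for ring D. This removes the most fragile group for the price of one silyl ether. The forward steps must acylate a hindered axial alcohol and remove silicon without base, since base opens the β-alkoxy lactone.

17 ⇒ 16: the C16–O bond of ring D (oxygen insertion next to C15). The lactone is traced to a spiro cyclobutanone whose two arms are identical, so C13 stops being a stereocentre. The forward oxidation must tell two diastereotopic methylene groups apart, which calls for a chiral catalyst that can be chosen in either antipode.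

16 ⇒ 15 ⇒ 14: the C13–C14 and C15–C16 bonds (and two C–Cl bonds). Both ring-D carbons C14 and C15 arrive from a two-carbon ketene, with regiochemistry dictated by the polarity of an enol ether. The forward step must preserve an acid-sensitive exocyclic enol ether and dechlorinate without β-elimination.

14 ⇒ 13: the C13=C16 double bond. Ring D is thereby reduced to the lactone carbonyl of ring C. The forward methylenation demands that C13 be the only carbonyl group present, which is why C6 is carried as a silyl ether.

13 ⇒ 12: the C6–H and O–Si bonds. The C6 stereocentre is traded for a ketone. The forward hydride must arrive from the α face, which the syn-axial methyl groups on C4 and C10 enforce.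

12 ⇒ 10 (through 11): the C4–C5 bond, opening ring A. Cutting here removes the most hindered bond and one ring and leaves a monocyclic spirolactone with a simple prenyl-type chain. The forward step needs a C4 cation generated in the presence of the C5=C6 enol silane, and a thermodynamic preference for the trans ring fusion at the epimerisable C5.

10 ⇒ 9: the C10–C20 methyl bond and the O–Si bond. The quaternary C10 and the regiodefined enol silane arise in one operation from an enone. The forward step needs axial delivery of methyl to a β,β-disubstituted carbon anti to the C9–O bond, without loss of the carboxylate at C9.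

9 ⇒ 8: the C8–C17 methyl bond. This returns to a cross-conjugated dienone. The forward addition must choose C8 over C10 (substitution) and the face syn to the ring oxygen.

8 ⇒ 7: the C9–O bond. Ring B, ring C and the C9 stereocentre collapse to a flat phenol with a propanoic acid chain. The forward oxidation must distinguish the two faces of the arene, which differ only through the ortho chain, and must not oxidise the alkene.

7 ⇒ 6 ⇒ 5 ⇒ 4: the two O–CH3 bonds, the C11–C12 π bond, then the C11=C12 double bond itself. These are functional-group changes and one olefination of an aldehyde. The forward steps need a reduction that touches only the conjugated double bond and a demethylation that avoids Lewis acids.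

4 ⇒ 1 + 2 (through 3): the aryl–C1 bond. This reaches the two commercial building blocks. The forward sp2–sp3 coupling must tolerate the free aldehyde.

## Other disconnections considered

Alternative 1: The cut is through C5–C10 and C6–C7, opening rings A and B at once to the acyclic nitro-diene ketone A1. In the forward step a chiral primary amine catalyst would turn the isopropenyl ketone of A1 into a 2-aminodiene; C10 would add to the nitroalkene carbon C5 and the nitronate carbon C6 would then add to C7, giving the nitro-decalinone A2.
- In its favour: two rings, two C–C bonds and the stereocentres C5, C6 and C10 (C8 by equilibration next to the C9 ketone) would come from one catalytic step on an achiral chain, and the nitro group marks C6 for later oxygenation.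
- Against it here: the C5–C10 bond joins a neopentyl nitroalkene carbon to the fully substituted carbon of a tetrasubstituted enamine, the most congested bond of the molecule made by a sterically sensitive Michael addition. A2 still lacks rings C and D. Its C9 ketone, flanked by C10 and C8, would have to accept a three-carbon nucleophile from the equatorial side while enolisation and the acidic nitro group interfere.
- Comparison: on structure, Alternative 1 is the better plan for the carbocyclic core, since it is catalytic in chirality and builds the decalin in one operation. On mechanism the chosen plan is stronger, because a cation meeting an enol silane is far less sensitive to crowding than an enamine meeting a hindered nitroalkene. On step economy, A1 is short to make, which equals or beats the way to 10, but the work after A2 (Nef reaction, telling two ketones apart, C9 addition, both spiro rings) would outweigh that gain.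

Alternative 2: The cut is through C7–C8 and C9–C10, opening ring B between preformed rings A and C. In the forward step the silyloxy diene A3 would add across the exocyclic C8=C9 bond of the (Z)-ethylidene furanone A4 in a Diels–Alder reaction, giving the tricyclic enol silane A5.
- In its favour: it is the most convergent plan. The vicinal quaternary pair C9/C10 and C8 would be set together, the (Z) geometry of A4 translates into the cis relation of the C8 methyl and C9–O, and the polarity of diene and dienophile match. A5 already carries C16 and an enone at C13 for introducing C14–C15, so ring D is better prepared than in the chosen plan.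
- Against it here: the diene terminus C10 of A3 is tetrasubstituted and twisted by the neighbouring gem-dimethyl group, and A4 is a trisubstituted, donor-substituted dienophile, so the C9–C10 bond between two fully substituted carbons would form reluctantly. The endo/exo and facial selectivity that decide C10 relative to C9, and the absolute configuration, have no built-in control. The C11 carbonyl of A5 must later be removed.
- Comparison: on convergence and on the provision for ring D, Alternative 2 is the better. On mechanism and stereocontrol the chosen plan is safer, since it sets C8, C10 and C5 one at a time on a rigid ring. On step economy the two are about equal once the preparation of A3 and A4 and the deoxygenation at C11 are counted.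

Alternative 3: The cut is the C8–C9 bond, reopening ring B to the seco keto-enone A6. In the forward step SmI2 (divalent samarium) would reduce A6 and couple the C9 ketyl carbon with the enone β-carbon C8, giving the 9α-hydroxy-6-ketone A7 with the C8 methyl in place.
- In its favour: a ketyl radical tolerates crowding, C8 and C9 are set in the ring closure, and A7 has the C6 ketone and the 9α-oxygen in the right oxidation states. A free 9-hydroxyl group also opens a late oxa-Michael closure of ring C onto a butenolide under equilibrating conditions, which for C13 could be the equal of, or better than, the catalyst-controlled oxidation of the chosen plan.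
- Against it here: A6 already contains ring A with the C4–C5 bond, the quaternary C10 and the trans relation of C5 and C10 as a single enantiomer, so the hardest part is moved into the precursor. The enone may be reduced before the ketone, leading to simple conjugate reduction. The configuration at C9 rests on a chelate whose geometry is hard to predict.
- Comparison: on mechanism the two plans are equal, since each makes a hindered bond through a reactive intermediate that is indifferent to crowding. On structure the chosen plan gains ring B, ring C and C9 from one dearomatisation, whereas Alternative 3 postpones ring C. On step economy the chosen plan is shorter to its key-step precursor.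

Key step: step 8

Remark on the chemistry: α and β refer to the usual labdane drawing with the C10 methyl group β. Wherever a chiral reagent is used (steps 5 and 12), the antipode that leads to the drawn configuration is meant; the sense of induction is left to be established, and the (R)-form in step 12 is written for bookkeeping. The cinnamate is made by a Wittig reaction and reduced as its methyl ester, so malonic acid is not used.

## Route

Step 1
Reactants: 1 2-bromo-4-methoxybenzaldehyde; 2 5-bromo-2-methylpent-2-ene
Product: 4 4-methoxy-2-(4-methylpent-3-en-1-yl)benzaldehyde, via homoprenylzinc bromide 3 (not isolated)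
Conditions: 2, Zn dust, LiCl, THF, 50 °C; then 1, Pd(OAc)2 (2 mol%), SPhos (4 mol%), THF, rt
Reagents that add atoms: none
Why: Negishi coupling: zinc inserts into the primary C–Br bond of 2, and zerovalent palladium carrying SPhos couples 3 with the aryl bromide, which the ortho formyl group activates; an alkylzinc bromide does not add to an aldehyde at room temperature, so no protecting group is needed and no stereocentre is formed.

Step 2
Reactants: 4 4-methoxy-2-(4-methylpent-3-en-1-yl)benzaldehyde
Product: 5 methyl (E)-3-[4-methoxy-2-(4-methylpent-3-en-1-yl)phenyl]prop-2-enoate
Conditions: Ph3P=CHCO2Me, toluene, 80 °C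
Reagents that add atoms: methyl (triphenylphosphoranylidene)acetate, COC(=O)C=P(c1ccccc1)(c1ccccc1)c1ccccc1
Why: Wittig olefination with a stabilised ylide should give the (E)-cinnamate without added base; any (Z)-isomer is harmless because this double bond is reduced in step 3.

Step 3
Reactants: 5 methyl (E)-3-[4-methoxy-2-(4-methylpent-3-en-1-yl)phenyl]prop-2-enoate
Product: 6 methyl 3-[4-methoxy-2-(4-methylpent-3-en-1-yl)phenyl]propanoate
Conditions: Mg turnings, MeOH, 0 °C → rt
Reagents that add atoms: none
Why: Dissolving-metal conjugate reduction (Mg in MeOH) works by electron transfer to the aryl-conjugated enoate only, so the isolated trisubstituted alkene, which a catalytic hydrogenation would endanger, should be left alone.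

Step 4
Reactants: 6 methyl 3-[4-methoxy-2-(4-methylpent-3-en-1-yl)phenyl]propanoate
Product: 7 3-[4-hydroxy-2-(4-methylpent-3-en-1-yl)phenyl]propanoic acid
Conditions: NaSEt (5 equiv), DMF, 130 °C; then 1 M HCl, 0 °C
Reagents that add atoms: none
Why: Thiolate SN2 dealkylation removes both O-methyl groups (aryl ether and ester) in one basic operation; a Lewis-acid demethylation is avoided because it would ionise the homoprenyl alkene and close a tetralin onto the electron-rich arene.

Step 5
Reactants: 7 3-[4-hydroxy-2-(4-methylpent-3-en-1-yl)phenyl]propanoic acid
Product: 8 (5R)-6-(4-methylpent-3-en-1-yl)-1-oxaspiro[4.5]deca-6,9-diene-2,8-dione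
Conditions: preformed C2-symmetric ArI(OAc)2 [ArI = 2,2′-[(2-iodo-1,3-phenylene)bis(oxy)]bis(N-mesitylpropanamide)] (1.1 equiv, antipode chosen for the (5R)-spirolactone), CH2Cl2, −20 °C
Reagents that add atoms: none
Why: Oxidative dearomatising para-spirolactonisation of a 4-substituted phenol by a chiral trivalent-iodine reagent: the phenol oxygen binds iodine, the carboxyl group attacks the para carbon (5-exo) and the aryl iodide departs, while the C2-symmetric lactamide arms differentiate the two ring faces, which differ through the ortho homoprenyl group, and so set C9. The reagent is used preformed and stoichiometric so that no peracid meets the trisubstituted alkene.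

Step 6
Reactants: 8 (5R)-6-(4-methylpent-3-en-1-yl)-1-oxaspiro[4.5]deca-6,9-diene-2,8-dione
Product: 9 (5R,10R)-10-methyl-6-(4-methylpent-3-en-1-yl)-1-oxaspiro[4.5]dec-6-ene-2,8-dione
Conditions: Me2CuLi (from MeLi and CuI, 1.3 equiv), THF/Et2O, −78 °C; aq. NH4Cl
Reagents that add atoms: lithium dimethylcuprate, [Li+].C[Cu-]C
Why: Conjugate addition of a Gilman cuprate to a cross-conjugated cyclohexadienone: C8 is the only unsubstituted β-carbon, and attack should occur on the face syn to the ring oxygen (anti to the C11 methylene), the usual electrostatically controlled preference of 4-alkyl-4-oxy dienones, so the C8 methyl ends cis to the C9–O bond (8α). The lactone is inert to the cuprate at −78 °C.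

Step 7
Reactants: 9 (5R,10R)-10-methyl-6-(4-methylpent-3-en-1-yl)-1-oxaspiro[4.5]dec-6-ene-2,8-dione
Product: 10 (5R,6S,10R)-6,10-dimethyl-6-(4-methylpent-3-en-1-yl)-8-(trimethylsilyloxy)-1-oxaspiro[4.5]dec-7-en-2-one
Conditions: Me2CuLi (3 equiv), TMSCl (5 equiv), THF, −78 → −40 °C; Et3N, pentane, cold aq. NaHCO3
Reagents that add atoms: lithium dimethylcuprate, [Li+].C[Cu-]C; chlorotrimethylsilane, C[Si](C)(C)Cl
Why: Chlorosilane-accelerated cuprate addition to a β,β-disubstituted enone: in the half-chair with the C8 methyl equatorial the C9–O bond is axial, and the stereoelectronically preferred axial attack at C10 anti to it places the new methyl group β and leaves the homoprenyl chain α. TMSCl both speeds the addition at this hindered carbon and traps the enolate on oxygen, which fixes the C5=C6 position of the enol silane.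

Step 8
Reactants: 10 (5R,6S,10R)-6,10-dimethyl-6-(4-methylpent-3-en-1-yl)-8-(trimethylsilyloxy)-1-oxaspiro[4.5]dec-7-en-2-one
Product: 12 (5S,8R,9R,10S)-6-oxo-14,15,16-trinorlabdan-13,9α-olide (5α-H; 8α-CH3; 10β-CH3), via cis-fused 5β-H ketone 11 (not isolated)
Conditions: HNTf2 (0.2 equiv), CH2Cl2 (0.01 M), −78 → −30 °C; then 1 M HCl, THF, rt; then DBU, toluene, 60 °C
Reagents that add atoms: none
Why: HNTf2 starts a proton chain in which the proton, carried by C6 silyloxocarbenium ions, adds to C3 of the homoprenyl alkene (Markovnikov) to give the tertiary C4 cation; C5 of the C5=C6 enol silane attacks it, and the resulting C6 silyloxocarbenium ion passes on its proton or its silyl group, so that hydrolytic work-up leaves the C6 ketone. The closest known reaction type is the acid-promoted cation–olefin cyclisation terminated by a silyl enol ether, that is, the intramolecular α-tert-alkylation of a ketone. Ring A closes through a chair-like transition state in a 6-endo-trig mode with respect to the protonated C3=C4 alkene and an enol-exo mode with respect to the nucleophile. The new stereocentre C5 is formed by attack along the π axis on the α face, the only face the α-oriented C10 tether can reach, which gives the cis-fused ketone 11. C5 is α to the ketone, and DBU should equilibrate it to the trans-fused 12, in which the C10 methyl is axial and both ring-A bonds are equatorial on ring B. Regioselectivity is secured by the tether, since only C5 (not C7 or the enol oxygen) can reach C4 in a six-membered ring. The chemoselectivity needed is that C–C bond formation outruns loss of the enol silane: C-protonation of the enol silane is reversible through silyl and proton exchange whereas attack on the C4 cation is not, and low temperature, high dilution and a substoichiometric charge of acid keep free ketone and free acid low. The lactone and the stereocentres C8, C9 and C10 have no position that ionises under these conditions except the tertiary C9–O bond, which the low temperature protects.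

Step 9
Reactants: 12 (5S,8R,9R,10S)-6-oxo-14,15,16-trinorlabdan-13,9α-olide
Product: 13 6β-(triethylsilyloxy)-14,15,16-trinorlabdan-13,9α-olide
Conditions: Et3SiH (3 equiv), (IPr)CuCl [IPr = 1,3-bis(2,6-diisopropylphenyl)imidazol-2-ylidene] (5 mol%), NaOtBu (10 mol%), toluene, rt
Reagents that add atoms: triethylsilane, CC[SiH](CC)CC
Why: Copper-hydride-catalysed hydrosilylation of a ketone: the bulky carbene–Cu–H adds to C6 from the α face because the β face is closed by the syn-axial C10 and 4β methyl groups, giving the axial 6β-oxygen (6R), and σ-bond metathesis with Et3SiH releases the silyl ether directly. Lactones are not reduced by copper hydride at this temperature.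

Step 10
Reactants: 13 6β-(triethylsilyloxy)-14,15,16-trinorlabdan-13,9α-olide
Product: 14 9α,13-epoxy-6β-(triethylsilyloxy)-14,15-dinorlabd-13(16)-ene
Conditions: Cp2TiMe2 (3 equiv), toluene, 70 °C, dark; filtration through basic alumina
Reagents that add atoms: dimethyltitanocene, [CH3-].[CH3-].[Ti+4].c1cc[cH-]c1.c1cc[cH-]c1
Why: Petasis methylenation: thermolysis of Cp2TiMe2 gives the titanium methylidene, which converts the lactone carbonyl, the only carbonyl group left, into the exocyclic enol ether under non-acidic conditions. The silyl ether is inert, which is why C6 is carried as a silyl ether and not as the acetate.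

Step 11
Reactants: 14 9α,13-epoxy-6β-(triethylsilyloxy)-14,15-dinorlabd-13(16)-ene
Product: 16 9α,13-epoxy-6β-(triethylsilyloxy)-15,16-cyclolabdan-15-one, via spiro dichlorocyclobutanone 15 (not isolated)
Conditions: Cl2CHCOCl, Et3N, Et2O, 0 °C → rt; filter; then Zn(Cu), NH4Cl, MeOH, rt
Reagents that add atoms: dichloroacetyl chloride, O=C(Cl)C(Cl)Cl
Why: [2+2] Cycloaddition of dichloroketene to an electron-rich enol ether: the nucleophilic methylene C16 bonds to the ketene carbonyl carbon and C13 to CCl2, so polarity fixes the regiochemistry, and the base-generated ketene avoids Lewis acids that would isomerise the enol ether. Zinc then removes both chlorine atoms under buffered conditions, which also erases the C13 configuration of 15 because the two arms of 16 become identical.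

Step 12
Reactants: 16 9α,13-epoxy-6β-(triethylsilyloxy)-15,16-cyclolabdan-15-one
Product: 17 (13S)-9α,13-epoxy-6β-(triethylsilyloxy)labdan-16,15-olide
Conditions: (R)-TRIP [3,3′-bis(2,4,6-triisopropylphenyl)-1,1′-binaphthyl-2,2′-diyl hydrogen phosphate] (10 mol%), 30% aq. H2O2, CHCl3, −40 °C
Reagents that add atoms: hydrogen peroxide, OO
Why: Baeyer–Villiger oxidation of a strained cyclobutanone with group selection by a chiral Brønsted acid: the acid activates ketone and H2O2, and the Criegee intermediate migrates one of the two diastereotopic methylene groups, which becomes C16 and thereby defines C13 (13S). The antipode of the acid that reinforces the bias of the chiral substrate is used, and the weakly acidic medium avoids Lewis-acid opening of the 3-alkoxycyclobutanone.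

Step 13
Reactants: 17 (13S)-9α,13-epoxy-6β-(triethylsilyloxy)labdan-16,15-olide
Product: 18 (13S)-6β-hydroxy-9α,13-epoxylabdan-16,15-olide
Conditions: HF·pyridine, THF, 0 °C → rt
Reagents that add atoms: none
Why: Fluoride-driven Si–O cleavage under buffered acidic conditions; a basic fluoride source is avoided because base could open ring C by β-elimination of the C13–O bond of the β-alkoxy lactone.

Step 14
Reactants: 18 (13S)-6β-hydroxy-9α,13-epoxylabdan-16,15-olide
Product: 19 (5S,6R,8R,9R,10S,13S)-6β-acetoxy-9α,13-epoxylabdan-16,15-olide
Conditions: Ac2O, DMAP, pyridine, 40 °C
Reagents that add atoms: acetic anhydride, CC(=O)OC(C)=O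
Why: DMAP-catalysed acylation of the hindered axial 6β-alcohol; no stereocentre is touched, and the amine bases are too weak to trigger the retro-oxa-Michael opening of ring C.

## Compound list

1 | 2-bromo-4-methoxybenzaldehyde | COc1ccc(C=O)c(Br)c1 | starting material
2 | 5-bromo-2-methylpent-2-ene | CC(C)=CCCBr | starting material
3 | (4-methylpent-3-en-1-yl)zinc bromide (homoprenylzinc bromide) | CC(C)=CCC[Zn]Br | intermediate (not isolated)
4 | 4-methoxy-2-(4-methylpent-3-en-1-yl)benzaldehyde | COc1ccc(C=O)c(CCC=C(C)C)c1 | intermediate
5 | methyl (E)-3-[4-methoxy-2-(4-methylpent-3-en-1-yl)phenyl]prop-2-enoate | COC(=O)/C=C/c1ccc(OC)cc1CCC=C(C)C | intermediate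
6 | methyl 3-[4-methoxy-2-(4-methylpent-3-en-1-yl)phenyl]propanoate | COC(=O)CCc1ccc(OC)cc1CCC=C(C)C | intermediate
7 | 3-[4-hydroxy-2-(4-methylpent-3-en-1-yl)phenyl]propanoic acid | OC(=O)CCc1ccc(O)cc1CCC=C(C)C | intermediate
8 | (5R)-6-(4-methylpent-3-en-1-yl)-1-oxaspiro[4.5]deca-6,9-diene-2,8-dione | O=C1C=C[C@]2(CCC(=O)O2)C(CCC=C(C)C)=C1 | intermediate
9 | (5R,10R)-10-methyl-6-(4-methylpent-3-en-1-yl)-1-oxaspiro[4.5]dec-6-ene-2,8-dione (methyl cis to the ring oxygen) | O=C1C[C@@H](C)[C@]2(CCC(=O)O2)C(CCC=C(C)C)=C1 | intermediate
10 | (5R,6S,10R)-6,10-dimethyl-6-(4-methylpent-3-en-1-yl)-8-(trimethylsilyloxy)-1-oxaspiro[4.5]dec-7-en-2-one (key-step precursor) | C[Si](C)(C)OC1=C[C@](C)(CCC=C(C)C)[C@@]2(CCC(=O)O2)[C@H](C)C1 | intermediate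
11 | (5R,8R,9R,10S)-6-oxo-14,15,16-trinorlabdan-13,9α-olide, cis-fused (5β-H) | O=C1C[C@@H](C)[C@]2(CCC(=O)O2)[C@@]2(C)CCCC(C)(C)[C@@H]12 | intermediate (not isolated)
12 | (5S,8R,9R,10S)-6-oxo-14,15,16-trinorlabdan-13,9α-olide, trans-fused (5α-H, 8α-CH3, 10β-CH3; key-step product) | O=C1C[C@@H](C)[C@]2(CCC(=O)O2)[C@@]2(C)CCCC(C)(C)[C@H]12 | intermediate
13 | (5S,6R,8R,9R,10S)-6β-(triethylsilyloxy)-14,15,16-trinorlabdan-13,9α-olide | CC[Si](CC)(CC)O[C@@H]1C[C@@H](C)[C@]2(CCC(=O)O2)[C@@]2(C)CCCC(C)(C)[C@H]12 | intermediate
14 | 9α,13-epoxy-6β-(triethylsilyloxy)-14,15-dinorlabd-13(16)-ene (exocyclic enol ether) | CC[Si](CC)(CC)O[C@@H]1C[C@@H](C)[C@]2(CCC(=C)O2)[C@@]2(C)CCCC(C)(C)[C@H]12 | intermediate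
15 | 14,14-dichloro-9α,13-epoxy-6β-(triethylsilyloxy)-15,16-cyclolabdan-15-one (both C13 epimers) | CC[Si](CC)(CC)O[C@@H]1C[C@@H](C)[C@]2(CCC3(CC(=O)C3(Cl)Cl)O2)[C@@]2(C)CCCC(C)(C)[C@H]12 | intermediate (not isolated)
16 | 9α,13-epoxy-6β-(triethylsilyloxy)-15,16-cyclolabdan-15-one (C13 not a stereocentre) | CC[Si](CC)(CC)O[C@@H]1C[C@@H](C)[C@]2(CCC3(CC(=O)C3)O2)[C@@]2(C)CCCC(C)(C)[C@H]12 | intermediate
17 | (13S)-9α,13-epoxy-6β-(triethylsilyloxy)labdan-16,15-olide | CC[Si](CC)(CC)O[C@@H]1C[C@@H](C)[C@]2(CC[C@]3(COC(=O)C3)O2)[C@@]2(C)CCCC(C)(C)[C@H]12 | intermediate
18 | (13S)-6β-hydroxy-9α,13-epoxylabdan-16,15-olide | O[C@@H]1C[C@@H](C)[C@]2(CC[C@]3(COC(=O)C3)O2)[C@@]2(C)CCCC(C)(C)[C@H]12 | intermediate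
19 | (5S,6R,8R,9R,10S,13S)-6β-acetoxy-9α,13-epoxylabdan-16,15-olide | CC(=O)O[C@@H]1C[C@@H](C)[C@]2(CC[C@]3(COC(=O)C3)O2)[C@@]2(C)CCCC(C)(C)[C@H]12 | target

## Step count and least certain steps

Total step count: 14. Longest linear sequence: 14 steps from 1 (the route is linear; 2 enters in step 1).

Step 8 (key step). The most likely failure is protonation at the wrong π system. The enol silane is more basic than the trisubstituted alkene, so the acid may strip silicon before the C4 cation is formed; the silyl-activated ketone can then be attacked at C6 by the alkene (a Prins-type closure to a bridged ring) instead of C5 attacking C4. A strong acid may also ionise the tertiary C9–O bond of the lactone. The fallback removes the proton from the problem and sets out from 9. Hydrochlorination of the alkene (HCl, CH2Cl2, −30 °C) would give (5R,10R)-6-(4-chloro-4-methylpentyl)-10-methyl-1-oxaspiro[4.5]dec-6-ene-2,8-dione F1. The cuprate/TMSCl addition of step 7 applied to it would give (5R,6S,10R)-6-(4-chloro-4-methylpentyl)-6,10-dimethyl-8-(trimethylsilyloxy)-1-oxaspiro[4.5]dec-7-en-2-one F2. TiCl4 in CH2Cl2 at −78 °C would ionise the tertiary chloride with no proton source present (Lewis-acid-mediated α-tert-alkylation of a silyl enol ether with a tertiary halide), forming the same C4–C5 bond. The same DBU equilibration brings the material back to the route at 12.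

Step 7. The likely failure is loss of the carboxylate from C9 instead of C–C bond formation. The copper-bound C10 is anti-periplanar to the axial C9–O bond, an acyloxy leaving group, so β-elimination with opening of ring C can compete with the slow reductive elimination at this hindered carbon; simple lack of reactivity is the second risk. The fallback avoids a copper intermediate and sets out from 9. Corey–Chaykovsky cyclopropanation (Me3S(O)I, NaH, DMSO), again anti to the C9–O bond, would give the cyclopropyl ketone in which a β-oriented CH2 bridges C5 and C10, F3. Reductive opening of the external cyclopropane bond with SmI2 (THF/DMPU, −78 °C), followed by trapping of the enolate with TMSCl/Et3N, would turn the bridging carbon into the C10 methyl group and give the C5=C6 enol silane, returning to the route at 10.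

Step 5. The likely failure is weak facial discrimination. The carboxyl group attacks the para carbon far from the chiral ligands on iodine, and the two faces differ only through the ortho chain, so the enantiomeric purity of 8 may be low. Participation of the alkene in the oxidised arene is a second risk. The fallback gives up asymmetric induction and sets out from 7. PhI(OAc)2 in CH2Cl2 would give racemic spirolactone; 8 is separated by chromatography on a chiral stationary phase from its enantiomer, (5S)-6-(4-methylpent-3-en-1-yl)-1-oxaspiro[4.5]deca-6,9-diene-2,8-dione F4. F4 is reduced back to 7 with Zn/AcOH (reductive rearomatisation) and oxidised again. The route is rejoined at 8.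

Step 12. The likely failure is poor group selection. The two methylene groups of 16 differ only through a remote oxygen-versus-carbon contrast at C13, so neither antipode of the catalyst may give a useful preference, or the substrate bias may oppose it. The fallback replaces kinetic selection by recycling through a reversible ring opening and sets out from 16. Unselective oxidation (mCPBA, NaHCO3, CH2Cl2) would give 17 together with its epimer, (13R)-9α,13-epoxy-6β-(triethylsilyloxy)labdan-16,15-olide F5. After separation, F5 is treated with DBU in toluene; β-elimination of the C13–O bond opens ring C to the butenolide 9α-hydroxy-6β-(triethylsilyloxy)labd-13-en-16,15-olide F6, which closes again by oxa-Michael addition to a mixture of F5 and 17. Repeating separation and equilibration returns the material to the route at 17.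

## Further compounds

F1 | step 8 | (5R,10R)-6-(4-chloro-4-methylpentyl)-10-methyl-1-oxaspiro[4.5]dec-6-ene-2,8-dione | O=C1C[C@@H](C)[C@]2(CCC(=O)O2)C(CCCC(C)(C)Cl)=C1
F2 | step 8 | (5R,6S,10R)-6-(4-chloro-4-methylpentyl)-6,10-dimethyl-8-(trimethylsilyloxy)-1-oxaspiro[4.5]dec-7-en-2-one | C[Si](C)(C)OC1=C[C@](C)(CCCC(C)(C)Cl)[C@@]2(CCC(=O)O2)[C@H](C)C1
F3 | step 7 | cyclopropyl ketone from 9 with a β-oriented CH2 bridging C5 and C10 (5,10-methano derivative of 9) | O=C1C[C@@H](C)[C@]2(CCC(=O)O2)[C@]3(CCC=C(C)C)C[C@H]13
F4 | step 5 | (5S)-6-(4-methylpent-3-en-1-yl)-1-oxaspiro[4.5]deca-6,9-diene-2,8-dione (enantiomer of 8) | O=C1C=C[C@@]2(CCC(=O)O2)C(CCC=C(C)C)=C1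
F5 | step 12 | (13R)-9α,13-epoxy-6β-(triethylsilyloxy)labdan-16,15-olide (C13 epimer of 17) | CC[Si](CC)(CC)O[C@@H]1C[C@@H](C)[C@]2(CC[C@@]3(COC(=O)C3)O2)[C@@]2(C)CCCC(C)(C)[C@H]12
F6 | step 12 | 9α-hydroxy-6β-(triethylsilyloxy)labd-13-en-16,15-olide (butenolide) | CC[Si](CC)(CC)O[C@@H]1C[C@@H](C)[C@](O)(CCC2=CC(=O)OC2)[C@@]2(C)CCCC(C)(C)[C@H]12
A1 | alternative 1 | (9E)-2,4,8,8-tetramethyl-10-nitrodeca-1,9-dien-3-one (racemic at C4 of the chain) | CC(=C)C(=O)C(C)CCCC(C)(C)/C=C/[N+](=O)[O-]
A2 | alternative 1 | 4,4,8α,10β-tetramethyl-6α-nitro-trans-decalin-9-one (labdane numbering) | [O-][N+](=O)[C@H]1C[C@@H](C)C(=O)[C@@]2(C)CCCC(C)(C)[C@H]12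
A3 | alternative 2 | tert-butyl(dimethyl){[1-(2,6,6-trimethylcyclohex-1-en-1-yl)ethenyl]oxy}silane | C=C(O[Si](C)(C)C(C)(C)C)C1=C(C)CCCC1(C)C
A4 | alternative 2 | (Z)-5-[(tert-butyldimethylsilyloxy)methyl]-2-ethylidenefuran-3(2H)-one | C/C=C1\OC(CO[Si](C)(C)C(C)(C)C)=CC1=O
A5 | alternative 2 | tricyclic spiro furan-3-one with C5=C6 tert-butyldimethylsilyl enol ether (rings A, B, C; 8α-CH3, 9α-O, 10β-CH3) | CC(C)(C)[Si](C)(C)OC1=C2C(C)(C)CCC[C@]2(C)[C@]3(OC(CO[Si](C)(C)C(C)(C)C)=CC3=O)[C@H](C)C1
A6 | alternative 3 | (E)-1-{2-[4-(tert-butyldimethylsilyloxy)butanoyl]-2,6,6-trimethylcyclohexyl}but-2-en-1-one, acyl groups trans (5α-H, 10β-CH3; 8,9-seco keto-enone) | C/C=C/C(=O)[C@H]1C(C)(C)CCC[C@]1(C)C(=O)CCCO[Si](C)(C)C(C)(C)C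
A7 | alternative 3 | 9α-hydroxy-8α-methyl-9β-[3-(tert-butyldimethylsilyloxy)propyl]-4,4,10-trimethyl-trans-decalin-6-one | O=C1C[C@@H](C)[C@](O)(CCCO[Si](C)(C)C(C)(C)C)[C@@]2(C)CCCC(C)(C)[C@H]12
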